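Take the leftover first: after 6.00 h the maple run still holds 74.2% of its starting material, and read against the earlier readings, that number is your way into the new flask.

| setting | maple | flask |
|---|---|---|
| starting material | 0.075 M | 0.050 M |
| coupling partner | 4 equiv | 4.00 equiv |
| scavenger | 0.50 equiv | 0.500 equiv |
| initiator | 9 mol% | 9 mol% |
| remark | run made earlier |  |
| time |  | 2.5 d |

maple run (percent of the starting material charged)

| time / h | starting material / % | target / % |
|---|---|---|
| 0.500 | 97.4 | 2.1 |
| 1.50 | 93.1 | 6.7 |
| 3.00 | 86.8 | 12.6 |
| 4.00 | 82.3 | 17.4 |
| 6.00 | 74.2 | 24.7 |

(readings scatter by 0.3 percentage points)

* part of the starting material that has reacted at 2.5 d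
* share of the unused coupling partner that is free and not bound as idle adduct, at 2.5 d

Run the maple flask slowly. In the first instants, at 0.500 h, you find 97.4% of starting material and 2.1% of target, which add up to 99.5%, so what goes reappears as target. For the middle and the end, use the clearing time, the time the whole charge of starting material takes to go at the rate seen so far: 22.7 h from the reading at 3.00 h, and 23.3 h from the last one. What matters next is whether that straight line lasts, and the readings cannot prove it, since 25.8% of the charge has gone and the first-order curve passes through them too.

My own reckoning commits to the line: I take the molar rate as proportional to initiator and to coupling partner, and zero order in starting material. The new flask has 0.667 of each maple charge, so the rate falls by the square of that and the charge falls once, and the clearing time becomes 1.45 d, shorter than the 2.5 d allowed. I therefore expect conversion close to complete, and I have no reckoning for fr. The forecast gives 80% for c and 92% for fr, noting that “the pseudo-first-order constant depends on the unknown orders”.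

The flask gives 98.8% for c and 89.9% for fr.

    scavenger + released group → scavenged by-product (k = 3.00 /M/min)
    2 first chain carrier → ended chains B (k = 3.00 × 10⁷ /M/s)
    2 second chain carrier → ended chains A (k = 2.00 × 10⁷ /M/s)
    coupling partner + first chain carrier → target + second chain carrier (k = 12000 /M/min)
    starting material + initiating radical → capped initiator + first chain carrier (k = 30000 /M/s)
    initiator → 2 initiating radical (k = 1.40 × 10⁻⁴ /min)
    coupling partner + released group ⇌ idle adduct, settled at all times (K = 21.0 /M)
    starting material + second chain carrier → released group + first chain carrier (k = 75000 /M/min)
    first chain carrier → ended carrier (k = 49.0 /min)

At 0.669 d in the flask, second chain carrier uses starting material 18 times as fast as initiating radical does, and first chain carrier passes to coupling partner 42 times as fast as it turns into ended carrier, its pairing to ended chains B not counted in that ratio, while the clearing time of 1.45 d stands below 2.5 d. In the neighbouring flask with 1.00 equiv of coupling partner, other charges held, the clearing time grows 4.00-fold to 5.81 d, which reckons 43.0% reacted at 2.5 d, and that flask has reacted 44.9%.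

The earlier runs and the new flask were computed with made-up constants, and the scatter is random.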